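The target is read as a trans-dibenzylbutyrolactone lignan with one aryl ring cut open. Its 2-pyrone (O1, C2=O, C3–H, C4–CH2, C5–H, C6–CO2H) is a 4-hydroxy-3,5-dimethoxybenzyl ring (C1 bears the CH2) cleaved between arene C4 and C5: pyrone C4, C3, C2 are arene C1, C6, C5; pyrone C5, C6 and the carboxyl carbon are arene C2, C3, C4. In one flask the 3-methoxy-ortho-quinone of the (3R,4R) syringyl lactone, made by periodate oxidation, takes a peracid oxygen into the C4–C5 bond, and aqueous acid recloses the opened chain through an oxygen bridging former C5 and C3, the C3 methoxy group leaving as methanol.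

Key step: step 10

Remark on the chemistry (atom bookkeeping): the ring oxygen O1 of the pyrone is an oxygen of the carboxyl group formed at former arene C5 (or a water oxygen if the 2-oxo acid forms first). The oxygen of the methoxy group on arene C3 cannot end up in the ring, because that group departs as methanol.

Assumption (ligand sense): the (S,S) antipode of Et-DuPHOS, 1,2-bis[(2S,5S)-2,5-diethylphospholan-1-yl]benzene, is taken as the one that delivers the R acid 4. The sense is to be checked on lactone 6 by comparing its sign of rotation with the value recorded for the R enantiomer, and the (R,R) ligand is used if the check demands it.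

Lactone numbering used below: O1, C2 (C=O), C3, C4, C5.

Step 1
Reactants: 1 3,4-dimethoxybenzaldehyde; 2 dimethyl succinate
Product: 3 (E)-4-(3,4-dimethoxyphenyl)-3-(methoxycarbonyl)but-3-enoic acid
Conditions: NaOMe (1.5 equiv), MeOH, reflux; then aq. HCl
Reagents that add atoms: none
Why: Stobbe condensation: the succinate enolate adds to the aldehyde and the sequence ends irreversibly in the unsaturated carboxylate, which drives the reaction and should give the E alkene (aryl trans to the ester) as the more stable isomer.

Step 2
Reactants: 3 (E)-4-(3,4-dimethoxyphenyl)-3-(methoxycarbonyl)but-3-enoic acid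
Product: 4 (R)-4-(3,4-dimethoxyphenyl)-3-(methoxycarbonyl)butanoic acid
Conditions: [Rh(cod)((S,S)-Et-DuPHOS)]OTf (0.5 mol%), NaOMe (0.1 equiv), H2 (5 atm), MeOH, rt; then aq. HCl
Reagents that add atoms: none
Why: Rhodium-catalysed asymmetric hydrogenation of an itaconate-type half ester: carboxylate and alkene chelate the cationic monovalent rhodium centre, so the C2-symmetric bisphospholane decides the face of hydrogen delivery and sets C3 of the acid (the later lactone C4) as R by catalyst control.

Step 3
Reactants: 4 (R)-4-(3,4-dimethoxyphenyl)-3-(methoxycarbonyl)butanoic acid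
Product: 6 (R)-4-(3,4-dimethoxybenzyl)dihydrofuran-2(3H)-one, via hydroxy acid 5 (not isolated)
Conditions: KOH (1.0 equiv), EtOH; CaCl2, NaBH4, EtOH, −10 °C → rt; then 2 M aq. HCl, rt → 40 °C
Reagents that add atoms: none
Why: Chemoselective borohydride reduction followed by acid lactonisation: Ca(BH4)2 formed in the flask reduces the methyl ester while the potassium carboxylate is inert, and acidification closes the five-membered lactone (5-exo-trig) without touching the stereocentre.

Step 4
Reactants: 7 4-hydroxy-3,5-dimethoxybenzaldehyde (syringaldehyde)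
Product: 8 4-(benzyloxy)-3,5-dimethoxybenzaldehyde
Conditions: BnBr, K2CO3, DMF, 60 °C
Reagents that add atoms: benzyl bromide, BrCc1ccccc1
Why: Williamson ether synthesis: the phenoxide, made more acidic by the para formyl group, is benzylated by SN2, which masks the phenol against the strong base of step 7.

Step 5
Reactants: 8 4-(benzyloxy)-3,5-dimethoxybenzaldehyde
Product: 9 [4-(benzyloxy)-3,5-dimethoxyphenyl]methanol
Conditions: NaBH4, MeOH–THF, 0 °C
Reagents that add atoms: none
Why: Borohydride reduction of an aromatic aldehyde to the benzylic alcohol, with the benzyl and methyl ethers inert.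

Step 6
Reactants: 9 [4-(benzyloxy)-3,5-dimethoxyphenyl]methanol
Product: 10 4-(benzyloxy)-3,5-dimethoxybenzyl bromide
Conditions: PBr3 (0.4 equiv), CH2Cl2, 0 °C; used without storage
Reagents that add atoms: phosphorus tribromide, BrP(Br)Br
Why: Bromination of a benzylic alcohol through its phosphite ester with SN2 displacement by bromide, which is fast at an electron-rich benzylic carbon.

Step 7
Reactants: 6 (R)-4-(3,4-dimethoxybenzyl)dihydrofuran-2(3H)-one; 10 4-(benzyloxy)-3,5-dimethoxybenzyl bromide
Product: 11 (3R,4R)-3-[4-(benzyloxy)-3,5-dimethoxybenzyl]-4-(3,4-dimethoxybenzyl)dihydrofuran-2(3H)-one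
Conditions: LiN(SiMe3)2 (1.1 equiv), THF, −78 °C; then 10, DMPU, −78 → −30 °C
Reagents that add atoms: none
Why: SN2 alkylation of a lactone lithium enolate with a benzylic bromide: the electrophile approaches the planar enolate on the face opposite the C4 benzyl group, which sets C3 as R and should give the trans (3R,4R) lactone, also the more stable isomer (substrate control).

Step 8
Reactants: 11 (3R,4R)-3-[4-(benzyloxy)-3,5-dimethoxybenzyl]-4-(3,4-dimethoxybenzyl)dihydrofuran-2(3H)-one
Product: 12 (3R,4R)-3-(4-hydroxy-3,5-dimethoxybenzyl)-4-(3,4-dimethoxybenzyl)dihydrofuran-2(3H)-one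
Conditions: H2 (1 atm), 10% Pd/C, EtOAc–EtOH, rt
Reagents that add atoms: none
Why: Hydrogenolysis of a benzyl aryl ether over zerovalent palladium, which leaves the lactone, the methyl ethers and both stereocentres untouched.

Step 9
Reactants: 12 (3R,4R)-3-(4-hydroxy-3,5-dimethoxybenzyl)-4-(3,4-dimethoxybenzyl)dihydrofuran-2(3H)-one
Product: 13 5-{[(3R,4R)-4-(3,4-dimethoxybenzyl)-2-oxotetrahydrofuran-3-yl]methyl}-3-methoxycyclohexa-3,5-diene-1,2-dione
Conditions: NaIO4 (1.1 equiv), AcOH–H2O, 0–5 °C, dark, short contact; extraction into cold CH2Cl2, drying, use at once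
Reagents that add atoms: water, O (supplies the new carbonyl oxygen at former arene C5)
Why: Periodate oxidative demethylation of a 2,6-dimethoxyphenol: the aryl periodate ester collapses with attack of water at a methoxy-bearing ortho carbon and loss of methanol, the two ortho positions are equivalent so a single 3-methoxy-ortho-quinone should form, and the non-phenolic veratryl ring is inert to periodate.

Step 10
Reactants: 13 5-{[(3R,4R)-4-(3,4-dimethoxybenzyl)-2-oxotetrahydrofuran-3-yl]methyl}-3-methoxycyclohexa-3,5-diene-1,2-dione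
Product: 16 4-{[(3R,4R)-4-(3,4-dimethoxybenzyl)-2-oxotetrahydrofuran-3-yl]methyl}-2-oxo-2H-pyran-6-carboxylic acid, via muconic anhydride 14 (not isolated), via methoxymuconic acid 15 (not isolated)
Conditions: mCPBA (1.05 equiv), CH2Cl2, 0 °C; then THF, 3 M aq. HCl, 45 °C
Reagents that add atoms: meta-chloroperbenzoic acid, OOC(=O)c1cccc(Cl)c1; water, O
Why: Proposed new method: the peracid adds to a quinone carbonyl of 13 (either one, the two modes converge) and the tetrahedral peroxy adduct rearranges by acyl shift, inserting oxygen into the former arene C4–C5 bond as a ring expansion to the seven-membered anhydride 14 (a Baeyer–Villiger step, not a ring closure), which aqueous acid opens to the cis,cis diacid 15. The methoxy enol ether of 15 is then protonated at former C2, an oxygen of the cis-held carboxyl on former C5 captures the oxocarbenium carbon (former C3) in a 6-exo-trig closure, and expulsion of methanol leaves the 2-pyrone with former C4 as the free carboxylic acid; prior hydrolysis of the enol ether to the 2-oxo acid and lactonisation of its enol ends at the same ring. The closest known reaction types are the peracid cleavage of ortho-quinones to cis,cis-muconic anhydrides, the acid hydrolysis of 2-alkoxyacrylic acids, the acid-induced closure of 2-oxohex-4-enedioic (oxalocrotonic) acids to 2-pyrone-6-carboxylic acids and the microbial fission of gallate to 2-pyrone-4,6-dicarboxylate; what is new is their combination in one flask on a 3-methoxy-ortho-quinone. No stereocentre is created, and C3 and C4 of the lactone are remote from the reacting ring and already in the stable trans arrangement. Chemoselectivity is needed between the quinone and the veratryl ring or lactone and is secured because only the quinone carbonyls are electrophilic enough for one equivalent of peracid at 0 °C. Regioselectivity is needed between the six-membered pyrone and a five-membered muconolactone and is secured by the methoxy group, which fixes the cationic site at former C3 and then acts as the leaving group, while the Z geometry inherited from the ring keeps the former C5 carboxyl within reach.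

Compound list
1 | 3,4-dimethoxybenzaldehyde (veratraldehyde) | COc1ccc(C=O)cc1OC | starting material
2 | dimethyl succinate | COC(=O)CCC(=O)OC | starting material
3 | (E)-4-(3,4-dimethoxyphenyl)-3-(methoxycarbonyl)but-3-enoic acid | COc1ccc(/C=C(\CC(=O)O)C(=O)OC)cc1OC | intermediate
4 | (R)-4-(3,4-dimethoxyphenyl)-3-(methoxycarbonyl)butanoic acid | COc1ccc(C[C@@H](C(=O)OC)CC(=O)O)cc1OC | intermediate
5 | (R)-3-(3,4-dimethoxybenzyl)-4-hydroxybutanoic acid (present as its carboxylate, not isolated) | COc1ccc(C[C@@H](CO)CC(=O)O)cc1OC | intermediate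
6 | (R)-4-(3,4-dimethoxybenzyl)dihydrofuran-2(3H)-one | COc1ccc(C[C@H]2COC(=O)C2)cc1OC | intermediate
7 | 4-hydroxy-3,5-dimethoxybenzaldehyde (syringaldehyde) | COc1cc(C=O)cc(OC)c1O | starting material
8 | 4-(benzyloxy)-3,5-dimethoxybenzaldehyde | COc1cc(C=O)cc(OC)c1OCc1ccccc1 | intermediate
9 | [4-(benzyloxy)-3,5-dimethoxyphenyl]methanol | COc1cc(CO)cc(OC)c1OCc1ccccc1 | intermediate
10 | 4-(benzyloxy)-3,5-dimethoxybenzyl bromide | COc1cc(CBr)cc(OC)c1OCc1ccccc1 | intermediate
11 | (3R,4R)-3-[4-(benzyloxy)-3,5-dimethoxybenzyl]-4-(3,4-dimethoxybenzyl)dihydrofuran-2(3H)-one | COc1ccc(C[C@H]2COC(=O)[C@@H]2Cc2cc(OC)c(OCc3ccccc3)c(OC)c2)cc1OC | intermediate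
12 | (3R,4R)-3-(4-hydroxy-3,5-dimethoxybenzyl)-4-(3,4-dimethoxybenzyl)dihydrofuran-2(3H)-one | COc1ccc(C[C@H]2COC(=O)[C@@H]2Cc2cc(OC)c(O)c(OC)c2)cc1OC | intermediate
13 | 5-{[(3R,4R)-4-(3,4-dimethoxybenzyl)-2-oxotetrahydrofuran-3-yl]methyl}-3-methoxycyclohexa-3,5-diene-1,2-dione (3-methoxy-5-alkyl-ortho-quinone) | COc1ccc(C[C@H]2COC(=O)[C@@H]2CC2=CC(=O)C(=O)C(OC)=C2)cc1OC | intermediate
14 | 5-{[(3R,4R)-4-(3,4-dimethoxybenzyl)-2-oxotetrahydrofuran-3-yl]methyl}-3-methoxyoxepine-2,7-dione (cis,cis-muconic anhydride, not isolated) | COc1ccc(C[C@H]2COC(=O)[C@@H]2CC2=CC(=O)OC(=O)C(OC)=C2)cc1OC | intermediate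
15 | (2E,4Z)-4-{[(3R,4R)-4-(3,4-dimethoxybenzyl)-2-oxotetrahydrofuran-3-yl]methyl}-2-methoxyhexa-2,4-dienedioic acid (cis,cis-2-methoxymuconic acid, not isolated) | COc1ccc(C[C@H]2COC(=O)[C@@H]2C/C(=C/C(=O)O)/C=C(/OC)\C(=O)O)cc1OC | intermediate
16 | 4-{[(3R,4R)-4-(3,4-dimethoxybenzyl)-2-oxotetrahydrofuran-3-yl]methyl}-2-oxo-2H-pyran-6-carboxylic acid (CNP0526356.1) | COc1ccc(C[C@H]2COC(=O)[C@@H]2Cc2cc(C(=O)O)oc(=O)c2)cc1OC | target

Total step count: 10.
Longest linear sequence: 7 steps (steps 1, 2, 3, 7, 8, 9, 10; the branch from syringaldehyde, steps 4, 5, 6, 7, 8, 9, 10, is equally long).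

Steps most likely to fail

Step 10. The cascade may stall or go astray in four ways:
- the opened diacid may close in the five-membered muconolactone mode;
- it may isomerise from Z to E before ring closure;
- the carboxyl-substituted enol ether may be protonated too slowly, so that the sequence stops at the diacid;
- excess peracid may attack the electron-rich veratryl ring.

The fallback uses known chemistry and brings in the pyrone ready-made. It sets out from lactone 6. Dimethyl oxalate and methyl 3-methylbut-2-enoate are condensed under KOMe (vinylogous Claisen condensation at the gamma methyl group) and lactonised with acid to methyl 4-methyl-2-oxo-2H-pyran-6-carboxylate F1. Wohl–Ziegler bromination (NBS, AIBN, PhCF3, reflux) gives methyl 4-(bromomethyl)-2-oxo-2H-pyran-6-carboxylate F2. The lithium enolate of 6 (LiN(SiMe3)2, THF, −78 °C) is added to F2 (inverse addition, to keep the enolate away from the pyrone ring) and should give the trans ester methyl 4-{[(3R,4R)-4-(3,4-dimethoxybenzyl)-2-oxotetrahydrofuran-3-yl]methyl}-2-oxo-2H-pyran-6-carboxylate F3. Acid hydrolysis of the methyl ester (aq. HCl, AcOH, 70 °C; the pyrone and the lactone tolerate acid) returns to the route at the target 16.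

Step 9. Periodate may deliver oxygen para to the phenol (quinol formation at the carbon bearing the benzylic CH2), oxidise the quinone further, or the reaction may be slow enough for the quinone to dimerise by cycloaddition or tautomerise to a quinone methide. The fallback makes the same quinone by simple two-electron oxidation of a preformed catechol under neutral, anhydrous conditions. It sets out from lactone 6. Commercial 3,4-dihydroxy-5-methoxybenzaldehyde is dibenzylated (BnBr, K2CO3, DMF) to 3,4-bis(benzyloxy)-5-methoxybenzaldehyde F4. Reduction (NaBH4, MeOH) gives [3,4-bis(benzyloxy)-5-methoxyphenyl]methanol F5, and PBr3 gives 3,4-bis(benzyloxy)-5-methoxybenzyl bromide F6. The lithium enolate of 6 is alkylated with F6 as in step 7 to give (3R,4R)-3-[3,4-bis(benzyloxy)-5-methoxybenzyl]-4-(3,4-dimethoxybenzyl)dihydrofuran-2(3H)-one F7. Hydrogenolysis (H2, 10% Pd/C) frees (3R,4R)-3-(3,4-dihydroxy-5-methoxybenzyl)-4-(3,4-dimethoxybenzyl)dihydrofuran-2(3H)-one F8. Oxidation with Ag2O and Na2SO4 in dry Et2O–CH2Cl2 at 0 °C, followed by filtration, returns to the route at quinone 13 as a solution ready for step 10.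

Step 7. Proton transfer from the product to unreacted enolate may lead to double alkylation, the electron-rich benzylic bromide may decompose by ionisation before it is captured, and the trans selectivity may be incomplete. The fallback replaces alkylation by aldol addition and reductive removal of the carbinol oxygen. It sets out from lactone 6 and aldehyde 8. The lithium enolate of 6 (LiN(SiMe3)2, THF, −78 °C) adds to 8 to give (3S,4R)-3-[(4-benzyloxy-3,5-dimethoxyphenyl)(hydroxy)methyl]-4-(3,4-dimethoxybenzyl)dihydrofuran-2(3H)-one F9 (trans at the ring, mixture of carbinol epimers; the descriptor at C3 changes only because of substituent priorities). Hydrogenolysis (H2, 10% Pd/C, AcOH, cat. HClO4) removes the benzylic hydroxyl and the benzyl ether together and returns to the route at phenol 12. Steps 5 and 6 are then not needed.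

Further compounds
F1 | step 10 | methyl 4-methyl-2-oxo-2H-pyran-6-carboxylate | COC(=O)c1cc(C)cc(=O)o1
F2 | step 10 | methyl 4-(bromomethyl)-2-oxo-2H-pyran-6-carboxylate | COC(=O)c1cc(CBr)cc(=O)o1
F3 | step 10 | methyl 4-{[(3R,4R)-4-(3,4-dimethoxybenzyl)-2-oxotetrahydrofuran-3-yl]methyl}-2-oxo-2H-pyran-6-carboxylate | COc1ccc(C[C@H]2COC(=O)[C@@H]2Cc2cc(C(=O)OC)oc(=O)c2)cc1OC
F4 | step 9 | 3,4-bis(benzyloxy)-5-methoxybenzaldehyde | COc1cc(C=O)cc(OCc2ccccc2)c1OCc1ccccc1
F5 | step 9 | [3,4-bis(benzyloxy)-5-methoxyphenyl]methanol | COc1cc(CO)cc(OCc2ccccc2)c1OCc1ccccc1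
F6 | step 9 | 3,4-bis(benzyloxy)-5-methoxybenzyl bromide | COc1cc(CBr)cc(OCc2ccccc2)c1OCc1ccccc1
F7 | step 9 | (3R,4R)-3-[3,4-bis(benzyloxy)-5-methoxybenzyl]-4-(3,4-dimethoxybenzyl)dihydrofuran-2(3H)-one | COc1ccc(C[C@H]2COC(=O)[C@@H]2Cc2cc(OC)c(OCc3ccccc3)c(OCc3ccccc3)c2)cc1OC
F8 | step 9 | (3R,4R)-3-(3,4-dihydroxy-5-methoxybenzyl)-4-(3,4-dimethoxybenzyl)dihydrofuran-2(3H)-one | COc1ccc(C[C@H]2COC(=O)[C@@H]2Cc2cc(O)c(O)c(OC)c2)cc1OC
F9 | step 7 | (3S,4R)-3-[(4-benzyloxy-3,5-dimethoxyphenyl)(hydroxy)methyl]-4-(3,4-dimethoxybenzyl)dihydrofuran-2(3H)-one, carbinol epimers | COc1ccc(C[C@H]2COC(=O)[C@@H]2C(O)c2cc(OC)c(OCc3ccccc3)c(OC)c2)cc1OC
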